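# Proposed synthesis of CNP0274454.1 by anionic oxy-Cope ring expansion

## Analysis of the target

Target 31 is a ten-membered carbocycle (C1 to C10, germacrane labels: methyl C14 on C10, methyl C15 on C4, the three-carbon unit C11 to C13 on C7) spanned by an ether oxygen between C4 and C9. The bridge creates two oxepanes that share the C4–O–C9 unit: ring A (O, C4, C3, C2, C1, C10, C9) and ring B (O, C4, C5, C6, C7, C8, C9). Ring B carries an isovalerate on C5 and a trans-fused α-methylene-γ-lactone (O6–C12(=O)–C11(=C13)–C7).

There are six stereocentres (4R, 5S, 6R, 7R, 9R, 10S). The one-atom bridge couples C4 and C9, H6 and H7 are anti, the C5 oxygen is anti to the bridge oxygen on C4, and C10 sits next to the bridgehead C9. The exo-methylene lactone is a Michael acceptor and must come late. An ester on O5 next to a free O6 can migrate, and C4 is a fully substituted ether carbon.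

The difficulty is to build two medium rings around one oxygen and at the same time control a contiguous array (C4 to C7) on a flexible frame. The strategy rests on one feature. Without the bridge, the carbocycle has oxygen on C9 and C4 in a 1,6 relationship with the C6/C7 pair between them. With a C9 ketone and a C4=C5 alkene this is an E-cyclodec-5-enone, the product pattern of an anionic oxy-Cope ring expansion of a cyclohexanol in which C4–C9 is a ring bond.

## Retrosynthetic reasoning

**Lactone (31 to 28 to 27).** The O6–C12 bond and the oxidation level of C12 are removed first. 31 comes from diol 28 by oxidative lactonisation through enal 29 and lactol 30, and 28 from isopropenyl compound 27 by allylic oxidation of the C12 methyl group. The fragile methylene lactone is thus made last from a robust isopropenyl group. The forward steps must oxidise the methyl group and not C7–H, and must lactonise onto O6 only.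

**Ester and O6 protection (27 to 26 to 24 plus 25).** The acyl C–O bond on O5 is cut back to alcohol 24 and anhydride 25, with O6 still carrying its 4-methoxybenzyl group. Acylating before O6 is freed makes the later lactonisation unambiguous. The oxidative deprotection is neutral and does not invite acyl migration.

**Ether bridge (24 to 23 to 22).** The O–C4 bond is cut. Epoxy alcohol 23 opens across the ring, with O9 attacking the tertiary carbon C4 and inverting it, while the epoxide oxygen stays on C5. One operation closes both oxepanes and sets C4 and C5. The forward reaction needs epoxidation of the C4=C5 bond of 22 on its outer face and attack at C4 rather than C5.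

**C9 carbinol (22 to 21).** The alcohol comes from ketone 21 by hydride reduction. In 31, C9 has the sense of the carbinol carbon of 18 with hydrogen in place of C4, which is what attack anti to the C10–C1 ring bond delivers.

**Key disconnection (21 to 20 to 19 to 18).** C6–C7 is cut and C4–C9 is rejoined. This turns the ten-membered ketone into trans-1,2-dialkenylcyclohexanol 18. The ring, the E alkene, the 1,6 oxygen pattern and the C6/C7 pair are then traced to two stereocentres on a cyclohexane and two E alkenes.

**Dienyl arm (18 to 16 to 13 plus 14).** The C8–C9 bond is cut. Enyne 14, as its acetylide 15, adds to ketone 13, and trans-reduction of propargylic alcohol 16 fixes the E diene. A slim acetylide adds axially, anti to the axial arm on C4, which is the required sense.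

**Enol ether (13 to 11 plus 12, 11 to 9 plus 10).** The O–C6 bond is made by copper-mediated coupling of E-alkenylboronate 11 with alcohol 12, and C5=C6 by borylolefination of aldehyde 9 with 10. Both steps are stereospecific or strongly E-selective. A Wittig-type enol ether synthesis would not guarantee the E geometry on which C6 depends.

**Quaternary carbon (9 to 6 to 5 to 4 to 1 plus 2).** C4 is set by enantioselective decarboxylative allylation of enol carbonate 4, made from 1 and 2. The allyl group is shortened to formyl by isomerisation (6) and ozonolysis. C10 is set at the keto aldehyde stage by equilibration, where the small axial formyl group favours the cis-dimethyl epimer 9.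

## Alternatives that were turned down

**Alternative 1:** The C1–C2 bond of ring A is disconnected and made by Ramberg–Bäcklund contraction. Sulfone A2 has ring B complete and holds C2 and C1 together through SO2 in an eight-membered ring. It is α-halogenated under base, closes to the episulfone and loses SO2 to give cycloalkene A1, which is hydrogenated later.
- For: the contraction is dependable for seven-membered rings and has no stereochemical outcome to control. The oxygen bridge never has to form across a ten-membered ring. On reliability of the key step alone it is stronger than an oxy-Cope.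
- Against: the step makes one C–C bond and no stereocentre. Ring B, with the tetrasubstituted C4 and the whole C4 to C9 array, must be built first by other chemistry. Sulfur is brought in and removed, the acetonide on O5/O6 must be differentiated later, and the lactone with its methylene group must still be grown from the benzyloxyethyl chain of A1.
- Comparison: more steps follow its key step than the whole end-game here. In place of a risk-free key step, the chosen route offers one that builds the ring and the C6/C7 pair at once.

**Alternative 2:** The C7–C11 bond is disconnected and the lactone is annulated last. Diazo ester A4 (diazophosphonoacetate on O6, isovalerate on O5, C7 a methylene group) gives a carbenoid with Rh2(OAc)4 that inserts into a C7–H bond to give phosphono lactone A3. Olefination with formaldehyde would then finish.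
- For: 1,5-insertion to a five-membered ring is the normal course, the phosphonate doubles as the handle for the methylene group, and the ester is already in place. On end-game economy it is clearly stronger than steps 12 to 15 here.
- Against: the insertion must take the C7 hydrogen trans to O6, whereas five-ring annulation on a ring usually prefers cis fusion. The C5 methine is also 1,5-related, and the bridge oxygen can trap the carbenoid as an ylide. The plan presupposes the bicyclic ether with five stereocentres and does not say how it is made.
- Comparison: the chosen route builds that core and sets C7 through alkene geometry in a chair, not through a conformational preference of an insertion.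

**Alternative 3:** The O–C4 bond is disconnected and C4 is reconnected to C9. trans-Decalin A6 carries a 4-nitroperbenzoate on the ring-fusion carbon C9. Ionisation of the O–O bond with 1,2-shift of C4 from carbon to oxygen (retention at C4) and collapse of the ion pair gives bridged ketal ester A5 (Criegee rearrangement).
- For: this is the classical behaviour of ring-fusion decalyl peresters and gives the 11-oxabicyclo[4.4.1]undecane directly. C4 is transferred with retention. The bridgehead C9 can have only one configuration, so no face selectivity arises there; on that point it is stronger than the chosen route.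
- Against: C10 and C8 can migrate in competition with C4. C9 ends with an extra oxygen that must be removed by reduction through a strained bridgehead oxocarbenium ion. A6 is a trans-decalin with six stereocentres and a ring-fusion peroxide beside a lactone, which needs a long synthesis, and methylenation is still to come.
- Comparison: the chosen route reaches the same 1,6 oxygen pattern from a monocyclic ketone in one step and needs only a simple ketone reduction at C9. The price is that this reduction must be face-selective (step 10).

Key step: step 9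

Remarks on the chemistry:
- Locants C1 to C15 in the text are the germacrane labels defined above.
- It is assumed that the remote C6 methyl group of 4 does not change the sense of induction of the PHOX ligand in step 2.
- Commercial 1 is used as its cis/trans mixture, because both α-centres are reset.

## Steps

Step 1
Reactants: 1 2,6-dimethylcyclohexanone; 2 allyl chloroformate
Product: 4 2,6-dimethylcyclohex-1-en-1-yl prop-2-en-1-yl carbonate (racemic), via sodium enolate 3 (not isolated)
Conditions: NaN(SiMe3)2, TMEDA, THF, −78 °C; then 2, −78 °C to 0 °C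
Reagents that add atoms: none
Why: The two α-positions of 1 are equivalent, so deprotonation gives one tetrasubstituted enolate, which the hard chloroformate acylates on oxygen (enol carbonate formation).

Step 2
Reactants: 4
Product: 5 (2R)-2,6-dimethyl-2-(prop-2-en-1-yl)cyclohexan-1-one as both C6 epimers
Conditions: Pd2(dba)3 (2.5 mol %), (R)-t-BuPHOX [(R)-4-tert-butyl-2-(2-diphenylphosphanylphenyl)-4,5-dihydrooxazole] (6 mol %), THF, 25 °C
Reagents that add atoms: none
Why: Decarboxylative asymmetric Tsuji allylation: zerovalent palladium ionises the allyl carbonate, CO2 is lost and the allyl group recombines at the tetrasubstituted enolate carbon, with the ligand choosing the enolate face. The (R) ligand is chosen because the (S) ligand is known to give (S) α-quaternary ketones from 2-alkylcyclohexanone enol carbonates; the C6 methyl is a spectator here and is corrected in step 4.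

Step 3
Reactants: 5
Product: 6 (2R)-2,6-dimethyl-2-[(E)-prop-1-en-1-yl]cyclohexan-1-one as both C6 epimers
Conditions: PdCl2(MeCN)2 (5 mol %), toluene, 70 °C
Reagents that add atoms: none
Why: Palladium hydride alkene isomerisation moves the terminal double bond one position inward; the quaternary carbon stops further migration, and the E/Z ratio does not matter because the alkene is cleaved next.

Step 4
Reactants: 6
Product: 9 (1R,3S)-1,3-dimethyl-2-oxocyclohexane-1-carbaldehyde, via secondary ozonide 7 (not isolated), via epimeric keto aldehyde 8 (not isolated)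
Conditions: O3, CH2Cl2, −78 °C; PPh3, −78 °C to 25 °C; then CSA (5 mol %), CH2Cl2, 25 °C; chromatography, minor epimer resubmitted
Reagents that add atoms: ozone, [O-][O+]=O
Why: Ozonolysis with reductive work-up cuts the propenyl group down to a formyl group on the quaternary carbon, which cannot enolise. Acid-catalysed enolisation towards C3 (label C10) then equilibrates the only epimerisable centre; the epimer with both methyl groups equatorial and the small formyl group axial should dominate, because formyl has a much lower A value than methyl.

Step 5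
Reactants: 9; 10 2-(dichloromethyl)-4,4,5,5-tetramethyl-1,3,2-dioxaborolane
Product: 11 (2R,6S)-2,6-dimethyl-2-[(E)-2-(4,4,5,5-tetramethyl-1,3,2-dioxaborolan-2-yl)ethenyl]cyclohexan-1-one
Conditions: 10 (2 equiv), CrCl2 (8 equiv), LiI (4 equiv), THF, 25 °C
Reagents that add atoms: none
Why: Takai–Utimoto borylolefination: the geminal dichromium species adds to the aldehyde only, and anti elimination of the β-oxido chromium intermediate gives the E alkenylboronate; E selectivity is best for α-branched aldehydes, and the neutral medium leaves the α-methyl centre alone.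

Step 6
Reactants: 11; 12 4-methoxybenzyl alcohol
Product: 13 (2R,6S)-2-{(E)-2-[(4-methoxyphenyl)methoxy]ethenyl}-2,6-dimethylcyclohexan-1-one
Conditions: Cu(OAc)2 (2 equiv), Et3N (4 equiv), 12 (10 equiv), 4 Å molecular sieves, CH2Cl2, 25 °C
Reagents that add atoms: none
Why: Chan–Lam-type coupling of an alkenylboronate with an aliphatic alcohol: transmetalation to copper and C–O bond formation proceed with retention, so the E geometry of 11 is carried into the enol ether. The 4-methoxybenzyl group is chosen because it survives base and hydride and is later removed oxidatively beside an ester.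

Step 7
Reactants: 13; 14 2-methylbut-1-en-3-yne
Product: 16 (1R,2R,6S)-2-{(E)-2-[(4-methoxyphenyl)methoxy]ethenyl}-2,6-dimethyl-1-(3-methylbut-3-en-1-yn-1-yl)cyclohexan-1-ol, via lithium acetylide 15 (not isolated)
Conditions: 14, n-BuLi, THF, −78 °C; then 13, −78 °C to −20 °C; H2O
Reagents that add atoms: none
Why: 1,2-Addition of an alkynyllithium to a ketone. 13 sits in the chair with both methyl groups equatorial and the alkenyl arm axial, so the slim acetylide enters axially on the face opposite that arm; the new C8–C9 bond ends trans to the arm and cis to both methyl groups, which sets C9.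

Step 8
Reactants: 16
Product: 18 (1S,2R,6S)-2-{(E)-2-[(4-methoxyphenyl)methoxy]ethenyl}-2,6-dimethyl-1-[(E)-3-methylbuta-1,3-dien-1-yl]cyclohexan-1-ol, via cyclic alkenylaluminate 17 (not isolated)
Conditions: NaAlH2(OCH2CH2OMe)2, THF, 0 °C to 25 °C; then aq NaOH
Reagents that add atoms: none
Why: Alkoxide-directed trans-hydroalumination of a propargylic alcohol: hydride goes to C8 from the oxygen-bound aluminium, aluminium ends on C7 in a five-membered ring, and protonolysis with retention gives only the E alkene. The isopropenyl and enol ether double bonds are not reduced, and the change of CIP descriptor at C1 is formal.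

Step 9
Reactants: 18
Product: 21 (3R,4S,10S,5E)-4-[(4-methoxyphenyl)methoxy]-6,10-dimethyl-3-(prop-1-en-2-yl)cyclodec-5-en-1-one, via potassium alkoxide 19 (not isolated), via potassium enolate 20 (not isolated)
Conditions: KH (3 equiv), 18-crown-6 (3 equiv), THF, 0 °C to 25 °C; then AcOH, −78 °C
Reagents that add atoms: none
Why: KH with 18-crown-6 gives the dissociated potassium alkoxide 19, and the charge-accelerated [3,3] shift across C7=C8–C9(O−)–C4–C5=C6 breaks the ring bond C4–C9 and makes C6–C7, giving enolate 20, which is protonated at C8 to ketone 21. The closest known reaction type is the anionic oxy-Cope ring expansion of trans-1,2-dialkenylcyclohexanols to E-cyclodec-5-enones. The ten-membered ring is not closed end to end: it arises by four-atom enlargement of the cyclohexane through a six-membered chair transition state, so the usual penalty of medium-ring cyclisation does not apply. Because the two alkenyl groups are trans, only the chair with both equatorial on the cyclohexane brings C6 and C7 together; in it the ring carbons C3 and C10 are equatorial on the reacting chair, which makes the new C4=C5 bond E. C6 is set by the E enol ether (aryl-methoxy group equatorial) and C7 by the E diene (isopropenyl equatorial), so H6 and H7 come out anti as the trans lactone needs, and the absolute sense follows from C4 and C9 of 18. The step needs chair over boat selectivity, [3,3] over [1,3] shift or fragmentation, and retention at C10; the trans relationship, the crown ether (reaction near room temperature) and a cold acetic acid quench that protonates the kinetic enolate at C8 serve these needs. The reactive chair carries the C4 and C10 methyl groups syn-axial, a cost of a few kcal/mol that may call for mild warming.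

Step 10
Reactants: 21
Product: 22 (1R,3R,4S,10S,5E)-4-[(4-methoxyphenyl)methoxy]-6,10-dimethyl-3-(prop-1-en-2-yl)cyclodec-5-en-1-ol
Conditions: LiBH(s-Bu)3, THF, −78 °C; then H2O
Reagents that add atoms: none
Why: Hydride reduction of the ketone. Under Felkin–Anh control by C10, the ring bond C10–C1 lies anti to the incoming bulky hydride and the methyl group flanks the carbonyl oxygen; this coincides with attack from outside the medium ring and should give the 9R carbinol.

Step 11
Reactants: 22
Product: 24 (1R,2S,3R,4R,6R,7S)-3-[(4-methoxyphenyl)methoxy]-1,7-dimethyl-4-(prop-1-en-2-yl)-11-oxabicyclo[4.4.1]undecan-2-ol, via epoxy alcohol 23 (not isolated)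
Conditions: mCPBA (1.05 equiv), CH2Cl2, −20 °C to 0 °C; then CSA (10 mol %), 0 °C to 25 °C
Reagents that add atoms: 3-chloroperbenzoic acid, OOC(=O)c1cccc(Cl)c1
Why: Peracid epoxidation takes the strained trisubstituted E alkene before the 1,1-disubstituted isopropenyl group and attacks its outer face, because allylic 1,3-strain keeps H6 in the alkene plane and the ring chain covers the inner face; this gives the 4S,5S epoxide. Acid then triggers transannular opening by O9 at the tertiary carbon C4 with inversion, which closes both oxepanes and leaves the epoxide oxygen as the C5 hydroxyl anti to the bridge.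

Step 12
Reactants: 24; 25 3-methylbutanoic anhydride
Product: 26 (1R,2S,3R,4R,6R,7S)-3-[(4-methoxyphenyl)methoxy]-1,7-dimethyl-4-(prop-1-en-2-yl)-11-oxabicyclo[4.4.1]undecan-2-yl 3-methylbutanoate
Conditions: 25 (3 equiv), DMAP (0.3 equiv), Et3N, CH2Cl2, 25 °C
Reagents that add atoms: none
Why: DMAP-catalysed acylation of the only free hydroxyl (C5), done while O6 is still protected so that the later lactonisation can involve O6 alone.

Step 13
Reactants: 26
Product: 27 (1R,2S,3R,4R,6R,7S)-3-hydroxy-1,7-dimethyl-4-(prop-1-en-2-yl)-11-oxabicyclo[4.4.1]undecan-2-yl 3-methylbutanoate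
Conditions: DDQ (1.3 equiv), CH2Cl2/pH 7 buffer, 0 °C
Reagents that add atoms: none
Why: Oxidative cleavage of the 4-methoxybenzyl ether (benzylic hydride abstraction, then hydrolysis of the oxocarbenium ion); the neutral medium spares the ester, the ether bridge and the isopropenyl group and gives little occasion for an O5 to O6 acyl shift.

Step 14
Reactants: 27
Product: 28 (1R,2S,3R,4R,6R,7S)-3-hydroxy-4-(3-hydroxyprop-1-en-2-yl)-1,7-dimethyl-11-oxabicyclo[4.4.1]undecan-2-yl 3-methylbutanoate
Conditions: SeO2 (20 mol %), t-BuOOH (3 equiv), CH2Cl2, 25 °C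
Reagents that add atoms: selenium dioxide, O=[Se]=O (catalytic oxygen carrier); tert-butyl hydroperoxide, CC(C)(C)OO (terminal oxygen source)
Why: Allylic oxidation by ene reaction and [2,3]-sigmatropic shift of the allylseleninic acid; on a 1,1-disubstituted alkene the methyl group (C12) reacts in preference to the methine C7–H. The hydroperoxide keeps selenium catalytic and the product mainly at the alcohol level; any enal formed converges in step 15.

Step 15
Reactants: 28
Product: 31 CNP0274454.1 (4R,5S,6R,7R,9R,10S), via enal 29 (not isolated), via lactol 30 (not isolated)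
Conditions: TEMPO (20 mol %), PhI(OAc)2 (2.5 equiv), CH2Cl2, 25 °C
Reagents that add atoms: none
Why: Oxoammonium oxidation takes the primary allylic alcohol to enal 29, the C6 hydroxyl adds to the aldehyde to close the five-membered lactol 30 (5-exo-trig), and a second oxidation gives the α-methylene lactone. The secondary C6 hydroxyl is not oxidised under these conditions and O5 is blocked, so only the 12,6-lactone can form.

## Compound list

1 | 2,6-dimethylcyclohexanone (cis/trans mixture) | CC1CCCC(C)C1=O | starting material
2 | allyl chloroformate | C=CCOC(Cl)=O | starting material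
3 | sodium 2,6-dimethylcyclohex-1-en-1-olate | CC1CCCC(C)=C1[O-].[Na+] | intermediate
4 | 2,6-dimethylcyclohex-1-en-1-yl prop-2-en-1-yl carbonate (racemic) | C=CCOC(=O)OC1=C(C)CCCC1C | intermediate
5 | (2R)-2,6-dimethyl-2-(prop-2-en-1-yl)cyclohexan-1-one, both C6 epimers | O=C1C(C)CCC[C@]1(C)CC=C | intermediate
6 | (2R)-2,6-dimethyl-2-[(E)-prop-1-en-1-yl]cyclohexan-1-one, both C6 epimers | O=C1C(C)CCC[C@]1(C)/C=C/C | intermediate
7 | (2R)-2,6-dimethyl-2-(5-methyl-1,2,4-trioxolan-3-yl)cyclohexan-1-one (secondary ozonide, stereoisomer mixture) | O=C1C(C)CCC[C@]1(C)C1OOC(C)O1 | intermediate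
8 | (1R)-1,3-dimethyl-2-oxocyclohexane-1-carbaldehyde, both C3 epimers | O=C1C(C)CCC[C@]1(C)C=O | intermediate
9 | (1R,3S)-1,3-dimethyl-2-oxocyclohexane-1-carbaldehyde | O=C1[C@@H](C)CCC[C@]1(C)C=O | intermediate
10 | 2-(dichloromethyl)-4,4,5,5-tetramethyl-1,3,2-dioxaborolane | ClC(Cl)B1OC(C)(C)C(C)(C)O1 | starting material
11 | (2R,6S)-2,6-dimethyl-2-[(E)-2-(4,4,5,5-tetramethyl-1,3,2-dioxaborolan-2-yl)ethenyl]cyclohexan-1-one | O=C1[C@@H](C)CCC[C@]1(C)/C=C/B1OC(C)(C)C(C)(C)O1 | intermediate
12 | 4-methoxybenzyl alcohol | COc1ccc(CO)cc1 | starting material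
13 | (2R,6S)-2-{(E)-2-[(4-methoxyphenyl)methoxy]ethenyl}-2,6-dimethylcyclohexan-1-one | O=C1[C@@H](C)CCC[C@]1(C)/C=C/OCc1ccc(OC)cc1 | intermediate
14 | 2-methylbut-1-en-3-yne | C=C(C)C#C | starting material
15 | lithium 3-methylbut-3-en-1-yn-1-ide | [Li+].[C-]#CC(C)=C | intermediate
16 | (1R,2R,6S)-2-{(E)-2-[(4-methoxyphenyl)methoxy]ethenyl}-2,6-dimethyl-1-(3-methylbut-3-en-1-yn-1-yl)cyclohexan-1-ol | C=C(C)C#C[C@@]1(O)[C@@H](C)CCC[C@]1(C)/C=C/OCc1ccc(OC)cc1 | intermediate
17 | sodium cyclic alkenylaluminate of 16 (five-membered O–C9–C8=C7–Al ring, two 2-methoxyethoxy groups on aluminium) | [Na+].C=C(C)C1=C[C@@]2(O[Al-]1(OCCOC)OCCOC)[C@@H](C)CCC[C@]2(C)/C=C/OCc1ccc(OC)cc1 | intermediate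
18 | (1S,2R,6S)-2-{(E)-2-[(4-methoxyphenyl)methoxy]ethenyl}-2,6-dimethyl-1-[(E)-3-methylbuta-1,3-dien-1-yl]cyclohexan-1-ol | C=C(C)/C=C/[C@@]1(O)[C@@H](C)CCC[C@]1(C)/C=C/OCc1ccc(OC)cc1 | intermediate
19 | potassium alkoxide of 18 | C=C(C)/C=C/[C@@]1([O-])[C@@H](C)CCC[C@]1(C)/C=C/OCc1ccc(OC)cc1.[K+] | intermediate
20 | potassium enolate of 21 (C8=C9 enolate, oxygen cis to C7; 4E) | C=C(C)[C@H]1/C=C(\[O-])[C@@H](C)CCC/C(C)=C/[C@@H]1OCc1ccc(OC)cc1.[K+] | intermediate
21 | (3R,4S,10S,5E)-4-[(4-methoxyphenyl)methoxy]-6,10-dimethyl-3-(prop-1-en-2-yl)cyclodec-5-en-1-one (labels: 6S,7R,10S) | C=C(C)[C@H]1CC(=O)[C@@H](C)CCC/C(C)=C/[C@@H]1OCc1ccc(OC)cc1 | intermediate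
22 | (1R,3R,4S,10S,5E)-4-[(4-methoxyphenyl)methoxy]-6,10-dimethyl-3-(prop-1-en-2-yl)cyclodec-5-en-1-ol (labels: 6S,7R,9R,10S) | C=C(C)[C@H]1C[C@@H](O)[C@@H](C)CCC/C(C)=C/[C@@H]1OCc1ccc(OC)cc1 | intermediate
23 | trans-4,5-epoxide of 22 (labels: 4S,5S,6R,7R,9R,10S; epoxide oxygen syn to the C6–O bond) | C=C(C)[C@H]1C[C@@H](O)[C@@H](C)CCC[C@]2(C)O[C@H]2[C@@H]1OCc1ccc(OC)cc1 | intermediate
24 | (1R,2S,3R,4R,6R,7S)-3-[(4-methoxyphenyl)methoxy]-1,7-dimethyl-4-(prop-1-en-2-yl)-11-oxabicyclo[4.4.1]undecan-2-ol | COc1ccc(CO[C@@H]2[C@@H](C(C)=C)C[C@H]3O[C@](C)(CCC[C@@H]3C)[C@H]2O)cc1 | intermediate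
25 | 3-methylbutanoic anhydride | CC(C)CC(=O)OC(=O)CC(C)C | starting material
26 | (1R,2S,3R,4R,6R,7S)-3-[(4-methoxyphenyl)methoxy]-1,7-dimethyl-4-(prop-1-en-2-yl)-11-oxabicyclo[4.4.1]undecan-2-yl 3-methylbutanoate | COc1ccc(CO[C@@H]2[C@@H](C(C)=C)C[C@H]3O[C@](C)(CCC[C@@H]3C)[C@H]2OC(=O)CC(C)C)cc1 | intermediate
27 | (1R,2S,3R,4R,6R,7S)-3-hydroxy-1,7-dimethyl-4-(prop-1-en-2-yl)-11-oxabicyclo[4.4.1]undecan-2-yl 3-methylbutanoate | O[C@@H]1[C@@H](C(C)=C)C[C@H]2O[C@](C)(CCC[C@@H]2C)[C@H]1OC(=O)CC(C)C | intermediate
28 | (1R,2S,3R,4R,6R,7S)-3-hydroxy-4-(3-hydroxyprop-1-en-2-yl)-1,7-dimethyl-11-oxabicyclo[4.4.1]undecan-2-yl 3-methylbutanoate | O[C@@H]1[C@@H](C(CO)=C)C[C@H]2O[C@](C)(CCC[C@@H]2C)[C@H]1OC(=O)CC(C)C | intermediate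
29 | (1R,2S,3R,4R,6R,7S)-3-hydroxy-1,7-dimethyl-4-(3-oxoprop-1-en-2-yl)-11-oxabicyclo[4.4.1]undecan-2-yl 3-methylbutanoate | O[C@@H]1[C@@H](C(C=O)=C)C[C@H]2O[C@](C)(CCC[C@@H]2C)[C@H]1OC(=O)CC(C)C | intermediate
30 | lactol of 31 (C12 hemiacetal, both anomers) | C=C1C(O)O[C@@H]2[C@@H]1C[C@H]1O[C@](C)(CCC[C@@H]1C)[C@H]2OC(=O)CC(C)C | intermediate
31 | CNP0274454.1, (4R,5S,6R,7R,9R,10S)-4,9-epoxy-5-(3-methylbutanoyloxy)germacr-11(13)-en-12,6-olide (labels of the analysis) | C=C1C(=O)O[C@@H]2[C@@H]1C[C@H]1O[C@](C)(CCC[C@@H]1C)[C@H]2OC(=O)CC(C)C | target

## Step count and least certain steps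

Total step count: 15. Longest linear sequence: 15 steps (1 to 31).

**Step 9 (key step).** The reactive chair of 19 has the C4 and C10 methyl groups syn-axial, so the rearrangement may be slow enough for fragmentation of the alkoxide or a [1,3] shift to compete. Proton exchange in enolate 20 before the quench could also erode the C10 configuration. Fallback: from 18, silylation (Me3SiOTf, Et3N, CH2Cl2, −78 °C) gives the trimethylsilyl ether F1. Neutral thermal [3,3] rearrangement (degassed toluene, sealed, about 200 °C) through the same chair gives the ring-expanded trimethylsilyl enol ether F2, in which no free enolate ever exists. K2CO3 in MeOH at 0 °C then returns ketone 21.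

**Step 4.** The equilibration may favour the cis-dimethyl epimer only modestly, and the non-enolisable β-keto aldehyde can lose its formyl group by nucleophilic cleavage, so material may be lost in recycling. Fallback: fix C10 before C4. From cis-enriched 1, enantioselective deprotonation with a chiral lithium amide (for example lithium bis(1-phenylethyl)amide of the appropriate configuration) and Me3SiCl at −100 °C gives the (6S) trimethylsilyl enol ether F3. Palladium-catalysed asymmetric allylation of F3 (diallyl carbonate, Pd2(dba)3, (R)-t-BuPHOX, catalytic tetrabutylammonium difluorotriphenylsilicate) gives the single epimer (2R,6S)-2-allyl-2,6-dimethylcyclohexanone F4 under non-epimerising conditions. Isomerisation as in step 3 gives the propenyl ketone F5, and ozonolysis through the ozonide F6 gives 9 directly, without the acid equilibration.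

**Step 6.** The copper coupling may be slow with the large excess of a benzylic alcohol, with protodeboronation of 11 or oxidation of 12 as competing processes. Fallback: reverse the polarity of the coupling. From 9, iodo-olefination (CHI3, CrCl2, THF, 0 °C) gives the E vinyl iodide F7. Copper-catalysed C–O coupling of F7 with 12 (CuI, 3,4,7,8-tetramethyl-1,10-phenanthroline, Cs2CO3, toluene, 80 °C) proceeds with retention and gives 13. The stronger base means the α-methyl centre must be watched.

**Step 10.** Facial selectivity may be poor or reversed if the ten-membered ketone reacts through a conformer in which the carbonyl has turned its other face outward. Fallback: from 21, whatever hydride gives mainly the 9S alcohol F8 is used. Mitsunobu inversion (4-nitrobenzoic acid, PPh3, diisopropyl azodicarboxylate) gives the 9R 4-nitrobenzoate F9, and K2CO3 in MeOH gives 22. Only the 9R epimer can close the out,out bridge in step 11, so that step also acts as a filter.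

**Step 11.** Three things can go wrong: loss of site selectivity (epoxidation of the isopropenyl group), epoxidation on the inner face, and opening of the epoxide at C5 to a six-membered ether instead of at C4. Fallback: use hydroxyl direction and change the end order. From 22, DDQ gives the diol F10. VO(acac)2 with t-BuOOH epoxidises only the allylic C4=C5 bond, syn to the C6 hydroxyl (the same face as required), to give the epoxy diol F11. CSA closes the bridge to the bicyclic diol F12. SeO2/t-BuOOH gives the triol F13, TEMPO/PhI(OAc)2 gives the hydroxy lactone F14, and acylation with 25 (DMAP) gives 31. This order also avoids any O5 to O6 acyl shift in steps 13 to 15, but it accepts a possible competition from the six-membered lactone onto O5, which is why it is not the main route.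

## Further compounds

F1 | step 9 | trimethylsilyl ether of 18 | C=C(C)/C=C/[C@@]1(O[Si](C)(C)C)[C@@H](C)CCC[C@]1(C)/C=C/OCc1ccc(OC)cc1
F2 | step 9 | trimethylsilyl enol ether of 21 (C8=C9, oxygen cis to C7) | C=C(C)[C@H]1/C=C(\O[Si](C)(C)C)[C@@H](C)CCC/C(C)=C/[C@@H]1OCc1ccc(OC)cc1
F3 | step 4 | {[(6S)-2,6-dimethylcyclohex-1-en-1-yl]oxy}trimethylsilane | C[Si](C)(C)OC1=C(C)CCC[C@@H]1C
F4 | step 4 | (2R,6S)-2,6-dimethyl-2-(prop-2-en-1-yl)cyclohexan-1-one | O=C1[C@@H](C)CCC[C@]1(C)CC=C
F5 | step 4 | (2R,6S)-2,6-dimethyl-2-[(E)-prop-1-en-1-yl]cyclohexan-1-one | O=C1[C@@H](C)CCC[C@]1(C)/C=C/C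
F6 | step 4 | (2R,6S)-2,6-dimethyl-2-(5-methyl-1,2,4-trioxolan-3-yl)cyclohexan-1-one | O=C1[C@@H](C)CCC[C@]1(C)C1OOC(C)O1
F7 | step 6 | (2R,6S)-2-[(E)-2-iodoethenyl]-2,6-dimethylcyclohexan-1-one | O=C1[C@@H](C)CCC[C@]1(C)/C=C/I
F8 | step 10 | C9 epimer of 22 (9S alcohol) | C=C(C)[C@H]1C[C@H](O)[C@@H](C)CCC/C(C)=C/[C@@H]1OCc1ccc(OC)cc1
F9 | step 10 | 4-nitrobenzoate of 22 (9R) | C=C(C)[C@H]1C[C@@H](OC(=O)c2ccc(cc2)[N+](=O)[O-])[C@@H](C)CCC/C(C)=C/[C@@H]1OCc1ccc(OC)cc1
F10 | step 11 | C6,C9 diol (22 without the 4-methoxybenzyl group) | C=C(C)[C@H]1C[C@@H](O)[C@@H](C)CCC/C(C)=C/[C@@H]1O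
F11 | step 11 | 4S,5S epoxide of F10 | C=C(C)[C@H]1C[C@@H](O)[C@@H](C)CCC[C@]2(C)O[C@H]2[C@@H]1O
F12 | step 11 | (1R,2S,3R,4R,6R,7S)-1,7-dimethyl-4-(prop-1-en-2-yl)-11-oxabicyclo[4.4.1]undecane-2,3-diol | O[C@@H]1[C@@H](C(C)=C)C[C@H]2O[C@](C)(CCC[C@@H]2C)[C@H]1O
F13 | step 11 | (1R,2S,3R,4R,6R,7S)-4-(3-hydroxyprop-1-en-2-yl)-1,7-dimethyl-11-oxabicyclo[4.4.1]undecane-2,3-diol | O[C@@H]1[C@@H](C(CO)=C)C[C@H]2O[C@](C)(CCC[C@@H]2C)[C@H]1O
F14 | step 11 | C5 hydroxy lactone (31 without the 3-methylbutanoyl group) | C=C1C(=O)O[C@@H]2[C@@H]1C[C@H]1O[C@](C)(CCC[C@@H]1C)[C@H]2O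
A1 | alternative 1 | oxabicyclo[4.4.1]undecene acetonide with C1=C2 alkene and 2-benzyloxyethyl group on C7 | CC1(C)O[C@@H]2[C@@H](CCOCc3ccccc3)C[C@H]3O[C@](C)(CC=C[C@@H]3C)[C@H]2O1
A2 | alternative 1 | bicyclic sulfone with SO2 between C2 and C1 (eight-membered thia ring) | CC1(C)O[C@@H]2[C@@H](CCOCc3ccccc3)C[C@H]3O[C@](C)(CCS(=O)(=O)C[C@@H]3C)[C@H]2O1
A3 | alternative 2 | α-diethylphosphono trans-fused lactone | CCOP(=O)(OCC)[C@H]1C(=O)O[C@@H]2[C@@H]1C[C@H]1O[C@](C)(CCC[C@@H]1C)[C@H]2OC(=O)CC(C)C
A4 | alternative 2 | C6 diazophosphonoacetate of the bicyclic diol C5 isovalerate | CCOP(=O)(OCC)C(=[N+]=[N-])C(=O)O[C@@H]1CC[C@H]2O[C@](C)(CCC[C@@H]2C)[C@H]1OC(=O)CC(C)C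
A5 | alternative 3 | C9 4-nitrobenzoyloxy 11-oxabicyclo[4.4.1]undecane lactone | C1C(=O)O[C@@H]2[C@@H]1C[C@@]1(OC(=O)c3ccc(cc3)[N+](=O)[O-])O[C@](C)(CCC[C@@H]1C)[C@H]2OCc1ccccc1
A6 | alternative 3 | trans-decalin lactone with 4-nitroperbenzoate on ring-fusion carbon C9 | C1C(=O)O[C@@H]2[C@@H]1C[C@]1(OOC(=O)c3ccc(cc3)[N+](=O)[O-])[C@](C)(CCC[C@@H]1C)[C@H]2OCc1ccccc1
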